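**Retrosynthetic overview**

- The target is a 3-alkyl-4-methylfuran-2,5-dione. Its only ring is closed last by forming the C3=C4 double bond in an intramolecular Horner–Wadsworth–Emmons olefination of an acyclic mixed anhydride of pyruvic acid and a 2-phosphono C18 acid.
- The enabling feature is the O1 atom flanked by the C2 and C5 carbonyl carbons. This C(=O)–O–C(=O) bridge is assembled from two carboxylic acids and serves as the tether. It holds the pyruvoyl ketone carbon 1,5 to the phosphonate-bearing carbon, activates both, and stays in the product. The endocyclic alkene can only be Z.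
- The 2-phosphono acid comes from tert-butyl diethylphosphonoacetate by alkylation with 11-bromoundec-1-ene, cross-metathesis with (S)-hept-6-en-2-yl acetate, hydrogenation and tert-butyl ester cleavage.
- The single stereocentre comes from (S)-propylene oxide (copper-catalysed opening with butenylmagnesium bromide), is acetylated at once and is carried through unchanged.

Key step: step 8

Remark: but-3-en-1-ylmagnesium bromide is taken as its commercial THF solution. Compounds 8–15 are mixtures of epimers at the phosphonate-bearing carbon (left undefined in the SMILES); this centre becomes sp2 in step 8.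

**Route**

Step 1
Reactants: 1 but-3-en-1-ylmagnesium bromide; 2 (S)-2-methyloxirane
Product: 3 (S)-hept-6-en-2-ol
Conditions: CuI (10 mol%), THF, −30 → 0 °C; then 1 M aq HCl
Reagents that add atoms: none
Why: Copper-catalysed SN2 opening of a terminal epoxide by a Grignard reagent should occur only at the unsubstituted CH2, so the C–O stereocentre of 2 is not touched and becomes C-2 (S) of 3.

Step 2
Reactants: 3 (S)-hept-6-en-2-ol
Product: 4 (S)-hept-6-en-2-yl acetate
Conditions: Ac2O, pyridine, DMAP (cat.), CH2Cl2, 0 °C → rt
Reagents that add atoms: acetic anhydride, CC(=O)OC(C)=O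
Why: DMAP-catalysed O-acylation of a secondary alcohol breaks no bond at the stereocentre, so the (S) configuration is retained.

Step 3
Reactants: 5 tert-butyl 2-(diethoxyphosphoryl)acetate; 6 11-bromoundec-1-ene
Product: 8 tert-butyl 2-(diethoxyphosphoryl)tridec-12-enoate, via sodium phosphonoacetate enolate 7 (not isolated)
Conditions: 5 (1.5 equiv), NaH (1.4 equiv), DMF, 0 °C; then 6, NaI (cat.), 60 °C
Reagents that add atoms: none
Why: SN2 C-alkylation of a phosphonate-stabilised ester enolate by a primary bromide (malonate-type alkylation), with excess 5 to hold back a second alkylation; the new C-2 centre is racemic and is erased in step 8.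

Step 4
Reactants: 8 tert-butyl 2-(diethoxyphosphoryl)tridec-12-enoate; 4 (S)-hept-6-en-2-yl acetate
Product: 9 tert-butyl (17S)-17-acetoxy-2-(diethoxyphosphoryl)octadec-12-enoate (E/Z mixture)
Conditions: 4 (3 equiv), second-generation Grubbs catalyst (5 mol%), 1,4-benzoquinone (10 mol%), CH2Cl2, 40 °C
Reagents that add atoms: none
Why: Olefin cross-metathesis of two unhindered terminal alkenes with loss of ethylene, biased toward the cross product by the excess of the volatile partner 4; the E/Z mixture is of no concern because step 5 saturates it.

Step 5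
Reactants: 9 tert-butyl (17S)-17-acetoxy-2-(diethoxyphosphoryl)octadec-12-enoate
Product: 10 tert-butyl (17S)-17-acetoxy-2-(diethoxyphosphoryl)octadecanoate
Conditions: H2 (1 atm), 10% Pd/C, EtOAc, rt
Reagents that add atoms: none
Why: Heterogeneous catalytic hydrogenation should converge both alkene isomers on one saturated chain and leave the acetate, tert-butyl ester, phosphonate and the non-allylic C-17 stereocentre untouched.

Step 6
Reactants: 10 tert-butyl (17S)-17-acetoxy-2-(diethoxyphosphoryl)octadecanoate
Product: 11 (17S)-17-acetoxy-2-(diethoxyphosphoryl)octadecanoic acid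
Conditions: TFA/CH2Cl2 (1:3), rt
Reagents that add atoms: none
Why: Acidolysis of the tert-butyl ester through the tert-butyl cation (loss of isobutene) is orthogonal to the secondary acetate and to the diethyl phosphonate.

Step 7
Reactants: 11 (17S)-17-acetoxy-2-(diethoxyphosphoryl)octadecanoic acid
Product: 12 (17S)-17-acetoxy-2-(diethoxyphosphoryl)octadecanoyl chloride
Conditions: (COCl)2 (1.5 equiv), DMF (cat.), CH2Cl2, 0 °C → rt; evaporate, use crude
Reagents that add atoms: oxalyl chloride, O=C(Cl)C(=O)Cl
Why: Vilsmeier-catalysed conversion of a carboxylic acid into its chloride under non-basic conditions, as used for dialkylphosphonoacetic acids, should touch neither the acetate nor the phosphonate esters.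

Step 8
Reactants: 12 (17S)-17-acetoxy-2-(diethoxyphosphoryl)octadecanoyl chloride; 13 pyruvic acid
Product: 16 (S)-16-(4-methyl-2,5-dioxo-2,5-dihydrofuran-3-yl)hexadecan-2-yl acetate (the target), via mixed pyruvic anhydride 14 (not isolated), via cyclic aldolate 15 (not isolated)
Conditions: 13 (1.5 equiv), iPr2NEt (3.5 equiv), CH2Cl2, −20 °C, slow addition of 12; then LiCl (3 equiv), MeCN, 0 °C → rt, 0.02 M; 1 M aq HCl work-up
Reagents that add atoms: none
Why: Proposed new method: the pyruvate carboxylate should acylate 12 to give mixed anhydride 14, LiCl/iPr2NEt (Masamune–Roush conditions) should then remove the C–H flanked by P=O and the anhydride C=O, the carbanion adds to the pyruvoyl ketone to give aldolate 15, and syn-elimination of diethyl phosphate through the fused oxaphosphetane forms the ring C3=C4 bond, i.e. an intramolecular Horner–Wadsworth–Emmons olefination across an anhydride tether. The closest known reaction types are the intramolecular HWE closure of α-(phosphonoacyloxy) ketones to butenolides and the Perkin-type condensation of arylglyoxylic acids with arylacetic acids in acetic anhydride, which builds the same bond of diarylmaleic anhydrides through a mixed anhydride. The furan-2,5-dione ring closes in the 5-(enolendo)-exo-trig aldol mode that operates in the butenolide-forming HWE reaction, and it should be easier here because an acyclic anhydride, unlike an ester, has no strong preference against the folded rotamer. No stereocentre is created: the endocyclic alkene can only be Z, both C-2 epimers of 14 and both diastereomers of 15 converge on it (the aldol addition is reversible and the isomer with P and O cis drains the mixture), and the remote (S)-acetate centre is not involved. The step needs chemoselectivity for intramolecular attack at the ketone over intermolecular C-acylation, pyruvate self-aldol and acyl exchange; this is secured by the 1,5-relationship of carbanion and ketone, the high electrophilicity of the α-dicarbonyl ketone, the acidity of the doubly activated C–H (a weak amine base suffices), high dilution, and the fact that symmetric anhydrides formed by exchange revert under carboxylate catalysis while only 14 can cyclise. The product is a thermodynamic sink, since a dialkylmaleic acid recloses spontaneously, so the acidic work-up should return any ring-opened material to 16.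

**Compound list**

1 | but-3-en-1-ylmagnesium bromide | C=CCC[Mg]Br | starting material
2 | (S)-2-methyloxirane ((S)-propylene oxide) | C[C@H]1CO1 | starting material
3 | (S)-hept-6-en-2-ol | C[C@H](O)CCCC=C | intermediate
4 | (S)-hept-6-en-2-yl acetate | CC(=O)O[C@@H](C)CCCC=C | intermediate
5 | tert-butyl 2-(diethoxyphosphoryl)acetate | CCOP(=O)(OCC)CC(=O)OC(C)(C)C | starting material
6 | 11-bromoundec-1-ene | C=CCCCCCCCCCBr | starting material
7 | sodium enolate of tert-butyl 2-(diethoxyphosphoryl)acetate | CCOP(=O)(OCC)C=C([O-])OC(C)(C)C.[Na+] | intermediate (not isolated)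
8 | tert-butyl 2-(diethoxyphosphoryl)tridec-12-enoate (racemic at C-2) | C=CCCCCCCCCCC(C(=O)OC(C)(C)C)P(=O)(OCC)OCC | intermediate
9 | tert-butyl (17S)-17-acetoxy-2-(diethoxyphosphoryl)octadec-12-enoate (E/Z mixture, both C-2 epimers) | CC(=O)O[C@@H](C)CCCC=CCCCCCCCCCC(C(=O)OC(C)(C)C)P(=O)(OCC)OCC | intermediate
10 | tert-butyl (17S)-17-acetoxy-2-(diethoxyphosphoryl)octadecanoate | CC(=O)O[C@@H](C)CCCCCCCCCCCCCCC(C(=O)OC(C)(C)C)P(=O)(OCC)OCC | intermediate
11 | (17S)-17-acetoxy-2-(diethoxyphosphoryl)octadecanoic acid | CC(=O)O[C@@H](C)CCCCCCCCCCCCCCC(C(=O)O)P(=O)(OCC)OCC | intermediate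
12 | (17S)-17-acetoxy-2-(diethoxyphosphoryl)octadecanoyl chloride | CC(=O)O[C@@H](C)CCCCCCCCCCCCCCC(C(=O)Cl)P(=O)(OCC)OCC | intermediate
13 | pyruvic acid (2-oxopropanoic acid) | CC(=O)C(=O)O | starting material
14 | (17S)-17-acetoxy-2-(diethoxyphosphoryl)octadecanoic 2-oxopropanoic anhydride | CC(=O)O[C@@H](C)CCCCCCCCCCCCCCC(C(=O)OC(=O)C(C)=O)P(=O)(OCC)OCC | intermediate (not isolated)
15 | lithium alkoxide of 3-[(15S)-15-acetoxyhexadecyl]-3-(diethoxyphosphoryl)-4-hydroxy-4-methyloxolane-2,5-dione | CC(=O)O[C@@H](C)CCCCCCCCCCCCCCC1(P(=O)(OCC)OCC)C(=O)OC(=O)C1(C)[O-].[Li+] | intermediate (not isolated)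
16 | (S)-16-(4-methyl-2,5-dioxo-2,5-dihydrofuran-3-yl)hexadecan-2-yl acetate | CC(=O)O[C@@H](C)CCCCCCCCCCCCCCC1=C(C)C(=O)OC1=O | target

**Step count and risks**

Total step count: 8. Longest linear sequence: 7 (steps 1, 2, 4, 5, 6, 7, 8).

Steps most likely to fail:

1. Step 8 (Proposed new method). Intermolecular acylation of the phosphonate carbanion, self-condensation of pyruvate, or acyl exchange to symmetric anhydrides may outrun the ring closure. The fallback uses known chemistry, sets out from 12 and returns at 16. It forms the same carbon–carbon bond at the lactone oxidation level and then raises the oxidation level. Compound 12 is esterified with hydroxyacetone (pyridine, CH2Cl2, 0 °C) to 2-oxopropyl (17S)-17-acetoxy-2-(diethoxyphosphoryl)octadecanoate F1. The established intramolecular HWE butenolide closure (LiCl, DBU, MeCN) should give (S)-16-(4-methyl-2-oxo-2,5-dihydrofuran-3-yl)hexadecan-2-yl acetate F2. Enolisation and silylation (TIPSOTf, Et3N, CH2Cl2) should give (S)-16-[4-methyl-2-(triisopropylsilyloxy)furan-3-yl]hexadecan-2-yl acetate F3. Oxidation with dimethyldioxirane (acetone, −78 °C) should give (2S)-16-(5-hydroxy-4-methyl-2-oxo-2,5-dihydrofuran-3-yl)hexadecan-2-yl acetate F4. TPAP/NMO (or Jones reagent) should then oxidise the lactol carbon to the second carbonyl and give 16.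

2. Step 4. Ruthenium-hydride-mediated double-bond migration before metathesis would scramble the chain length, giving homologues that cannot be separated after hydrogenation. Statistical homodimerisation would also lower the cross-coupling efficiency. The fallback replaces metathesis by an sp3–sp3 cross-coupling that fixes the chain length through the building blocks. It sets out from 5 and 4 and returns at 10, bypassing steps 3–5. Compound 5 is mono-alkylated with excess 1,9-dibromononane (NaH, DMF) to tert-butyl 11-bromo-2-(diethoxyphosphoryl)undecanoate F5. Compound 4 is hydroborated with 9-BBN-H (THF, rt) to (S)-7-(9-borabicyclo[3.3.1]nonan-9-yl)heptan-2-yl acetate F6. A palladium-catalysed alkyl–alkyl Suzuki–Miyaura coupling (Pd(OAc)2, PCy3, K3PO4·H2O, THF, rt) should join F6 and F5 to give 10.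

3. Step 3. Substitution at the unactivated bromide may be slow, with a second alkylation and E2 elimination competing under the basic conditions. The fallback installs the phosphorus after the carbon chain. It sets out from 6 and returns at 8. The lithium enolate of tert-butyl acetate (LDA, THF/DMPU, −78 °C → rt) is alkylated with 6 to tert-butyl tridec-12-enoate F7. The enolate of F7 (LDA, 2.2 equiv, THF, −78 °C) is then C-phosphorylated with diethyl chlorophosphate to give 8.

**Further compounds**

F1 | step 8 | 2-oxopropyl (17S)-17-acetoxy-2-(diethoxyphosphoryl)octadecanoate | CC(=O)O[C@@H](C)CCCCCCCCCCCCCCC(C(=O)OCC(C)=O)P(=O)(OCC)OCC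
F2 | step 8 | (S)-16-(4-methyl-2-oxo-2,5-dihydrofuran-3-yl)hexadecan-2-yl acetate | CC(=O)O[C@@H](C)CCCCCCCCCCCCCCC1=C(C)COC1=O
F3 | step 8 | (S)-16-[4-methyl-2-(triisopropylsilyloxy)furan-3-yl]hexadecan-2-yl acetate | CC(=O)O[C@@H](C)CCCCCCCCCCCCCCc1c(C)coc1O[Si](C(C)C)(C(C)C)C(C)C
F4 | step 8 | (2S)-16-(5-hydroxy-4-methyl-2-oxo-2,5-dihydrofuran-3-yl)hexadecan-2-yl acetate | CC(=O)O[C@@H](C)CCCCCCCCCCCCCCC1=C(C)C(O)OC1=O
F5 | step 4 | tert-butyl 11-bromo-2-(diethoxyphosphoryl)undecanoate | BrCCCCCCCCCC(C(=O)OC(C)(C)C)P(=O)(OCC)OCC
F6 | step 4 | (S)-7-(9-borabicyclo[3.3.1]nonan-9-yl)heptan-2-yl acetate | CC(=O)O[C@@H](C)CCCCCB1C2CCCC1CCC2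
F7 | step 3 | tert-butyl tridec-12-enoate | C=CCCCCCCCCCCC(=O)OC(C)(C)C
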